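## Retrosynthetic overview

1. Endgame: tigloylation of the C8–OH and desilylation of C15–O on the finished furanoheliangolide core.
2. The 3(2H)-furanone ring is formed last, by Au-catalysed 5-endo-dig addition of the C10 tertiary OH onto a C1 ynone held inside the ten-membered ring.
3. The ten-membered carbocycle and the trans α-methylene-γ-butyrolactone are formed together before that, by an intramolecular Cr(II) Barbier (Nozaki–Hiyama) allylation that makes C6–C7, followed by lactonisation.
4. The open-chain precursor comes from a Sonogashira coupling (C3–C4) of an alkyne fragment with a (Z)-β-iodoenal made from but-2-yne-1,4-diol.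
5. The alkyne fragment comes from (S)-γ-hydroxymethyl-γ-butyrolactone (C8 from the chiral pool, C10 by anti-selective enolate hydroxylation), ethynyl Grignard addition and a Morita–Baylis–Hillman reaction.

Assumption: germacranolide numbering is used (C1 ketone, C2=C3 furanone, C4=C5, C6/C7 lactone, C8 ester, C10 quaternary, C11=C13, C14 methyl, C15 CH2OH); the C1 carbinol and the Baylis–Hillman carbinol are carried as epimer mixtures because both centres are later destroyed.

## Route

**Step 1**
Reactants: 1, (S)-5-(hydroxymethyl)dihydrofuran-2(3H)-one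
Product: 2, (S)-5-{[(triethylsilyl)oxy]methyl}dihydrofuran-2(3H)-one
Conditions: TESCl, imidazole, CH2Cl2, 0 °C to rt
Reagents that add atoms: chlorotriethylsilane, CC[Si](Cl)(CC)CC
Why: Standard silylation of the primary alcohol; the C8 stereocentre (chiral pool) is untouched.

**Step 2**
Reactants: 2; 3, iodomethane
Product: 4, (3RS,5S)-3-methyl-5-{[(triethylsilyl)oxy]methyl}dihydrofuran-2(3H)-one
Conditions: LDA, THF, −78 °C; MeI, −78 to −40 °C
Reagents that add atoms: iodomethane (3), CI
Why: Lactone enolate C-alkylation installs C14; the new centre is re-enolised in the next step, so its configuration is irrelevant.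

**Step 3**
Reactants: 4
Product: 5, (3R,5S)-3-hydroxy-3-methyl-5-{[(triethylsilyl)oxy]methyl}dihydrofuran-2(3H)-one (OH trans, Me cis to the C5 side chain)
Conditions: KHMDS, THF, −78 °C; then 2-(phenylsulfonyl)-3-phenyloxaziridine; NH4Cl
Reagents that add atoms: Davis oxaziridine (adds O), O=S(=O)(c1ccccc1)N1OC1c1ccccc1
Why: Davis enolate hydroxylation; the oxidant attacks the planar enolate anti to the C5 CH2OTES group, which sets the quaternary C10 centre as R.

**Step 4**
Reactants: 5
Product: 6, (3R,5S)-3-methyl-5-{[(triethylsilyl)oxy]methyl}oxolane-2,3-diol (lactol, anomer mixture)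
Conditions: DIBAL-H (2.2 equiv), CH2Cl2, −78 °C
Reagents that add atoms: none
Why: Partial lactone reduction; the tetrahedral aluminate is stable at −78 °C, so reduction stops at the lactol.

**Step 5**
Reactants: 6; 7, ethynylmagnesium bromide
Product: 8, (3RS,4R,6S)-4-methyl-7-[(triethylsilyl)oxy]hept-1-yne-3,4,6-triol
Conditions: HC≡CMgBr (6 equiv), THF, 0 °C to rt
Reagents that add atoms: ethynylmagnesium bromide (7), C#C[Mg]Br
Why: Grignard addition to the ring-opened hydroxy-aldehyde form of the lactol brings in C2/C3; the C1 carbinol forms as a mixture and is oxidised later.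

**Step 6**
Reactants: 8
Product: 9, (3RS,4R,6S)-4-methyl-3,4,6,7-tetrakis[(triethylsilyl)oxy]hept-1-yne
Conditions: TESOTf (5 equiv), 2,6-lutidine, CH2Cl2, −78 to 0 °C
Reagents that add atoms: triethylsilyl triflate, CC[Si](CC)(CC)OS(=O)(=O)C(F)(F)F
Why: Exhaustive silylation (including the tertiary C10–OH) prevents lactol formation from the later γ-hydroxy aldehyde and masks all hydroxyls in one operation.

**Step 7**
Reactants: 9
Product: 10, (2S,4R,5RS)-4-methyl-2,4,5-tris[(triethylsilyl)oxy]hept-6-ynal
Conditions: (COCl)2, DMSO, CH2Cl2, −78 to −30 °C; then Et3N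
Reagents that add atoms: none
Why: Under Swern conditions a primary TES ether is cleaved and oxidised directly to the aldehyde while secondary and tertiary TES ethers survive; C8 is not affected.

**Step 8**
Reactants: 10; 11, methyl acrylate
Product: 12, methyl (3RS,4S,6R,7RS)-3-hydroxy-6-methyl-2-methylidene-4,6,7-tris[(triethylsilyl)oxy]non-8-ynoate
Conditions: methyl acrylate (excess, neat), DABCO (1 equiv), rt, 3–5 d
Reagents that add atoms: methyl acrylate (11), C=CC(=O)OC
Why: Morita–Baylis–Hillman reaction on an activated α-silyloxy aldehyde brings in C11–C13; the new carbinol configuration is erased by the later SN2′ bromination.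

**Step 9**
Reactants: 13, but-2-yne-1,4-diol
Product: 14, 4-[(tert-butyldiphenylsilyl)oxy]but-2-yn-1-ol
Conditions: diol (3 equiv), NaH (1 equiv), THF, 0 °C; TBDPSCl (1 equiv)
Reagents that add atoms: tert-butyldiphenylsilyl chloride, CC(C)(C)[Si](Cl)(c1ccccc1)c1ccccc1
Why: Mono-alkoxide monosilylation of a symmetrical diol; excess diol suppresses bis-silylation.

**Step 10**
Reactants: 14
Product: 15, (Z)-4-[(tert-butyldiphenylsilyl)oxy]-3-iodobut-2-en-1-ol (I cis to CH2OH)
Conditions: Red-Al, THF, 0 °C; EtOAc; then I2, −78 to 0 °C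
Reagents that add atoms: iodine, II
Why: Hydroxyl-directed trans-hydroalumination places Al on the distal alkyne carbon, and iodination with retention gives the (Z)-vinyl iodide that fixes the C4=C5 geometry.

**Step 11**
Reactants: 15
Product: 16, (Z)-4-[(tert-butyldiphenylsilyl)oxy]-3-iodobut-2-enal
Conditions: MnO2, CH2Cl2, rt
Reagents that add atoms: none
Why: Neutral allylic oxidation to the enal without Z/E isomerisation.

**Step 12**
Reactants: 12; 16
Product: 17, methyl (3RS,4S,6R,7RS,10E)-10-{[(tert-butyldiphenylsilyl)oxy]methyl}-3-hydroxy-6-methyl-2-methylidene-12-oxo-4,6,7-tris[(triethylsilyl)oxy]dodec-10-en-8-ynoate (CHO cis to the alkyne)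
Conditions: Pd(PPh3)2Cl2 (5 mol%), CuI (10 mol%), Et3N, THF, 0 °C to rt
Reagents that add atoms: none
Why: Sonogashira coupling of the activated β-iodoenal forms C3–C4 with retention of alkene geometry; the free carbinol, acrylate and aldehyde are tolerated at rt.

**Step 13**
Reactants: 17
Product: 18, methyl (2Z,4S,6R,7RS,10E)-2-(bromomethyl)-10-{[(tert-butyldiphenylsilyl)oxy]methyl}-6-methyl-12-oxo-4,6,7-tris[(triethylsilyl)oxy]dodeca-2,10-dien-8-ynoate
Conditions: NBS, Me2S, CH2Cl2, −20 to 0 °C
Reagents that add atoms: N-bromosuccinimide, O=C1CCC(=O)N1Br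
Why: Corey–Kim-type activation of the Baylis–Hillman alcohol and SN2′ attack of bromide gives the (Z)-2-(bromomethyl)enoate under neutral conditions; both carbinol epimers converge.

**Step 14**
Reactants: 18
Product: 19, (1RS,6R,7S,8S,10R)-15-[(tert-butyldiphenylsilyl)oxy]-1,8,10-tris[(triethylsilyl)oxy]germacra-4,11(13)-dien-2-yn-12,6-olide (ten-membered enyne ring, trans-fused α-methylene lactone; C7 is "S" only because of the O–Si priority, geometry as in the target)
Conditions: CrCl2 (10 equiv), THF (DMF co-solvent), rt, syringe-pump addition to about 2 mM; lactonisation in situ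
Reagents that add atoms: none
Why: Intramolecular Nozaki–Hiyama/Barbier 2-(alkoxycarbonyl)allylation through a chair transition state of the equilibrated allylchromium gives the anti C6/C7 adduct (trans-lactone after acyl transfer); the face is controlled by the C8 silyloxy centre within the macrocyclic transition state.

**Step 15**
Reactants: 19
Product: 20, (1RS,6R,7R,8S,10R)-15-[(tert-butyldiphenylsilyl)oxy]-1,8,10-trihydroxygermacra-4,11(13)-dien-2-yn-12,6-olide
Conditions: CSA (0.3 equiv), MeOH/CH2Cl2, 0 °C to rt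
Reagents that add atoms: none
Why: Acidic methanolysis removes the three TES ethers while the much more acid-stable primary TBDPS ether remains.

**Step 16**
Reactants: 20
Product: 21, (6R,7R,8S,10R)-15-[(tert-butyldiphenylsilyl)oxy]-8,10-dihydroxy-1-oxogermacra-4,11(13)-dien-2-yn-12,6-olide
Conditions: activated MnO2, CH2Cl2, rt
Reagents that add atoms: none
Why: MnO2 oxidises only the activated propargylic C1–OH (both epimers converge); the unactivated C8–OH and tertiary C10–OH are untouched.

**Step 17**
Reactants: 21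
Product: 22, (6R,7R,8S,10R)-15-[(tert-butyldiphenylsilyl)oxy]-8-hydroxy-1-oxo-3,10-epoxygermacra-2,4,11(13)-trien-12,6-olide (8-O-destigloyl-15-O-TBDPS lychnophorolide B)
Conditions: Ph3PAuCl/AgOTf (5 mol%), CH2Cl2, rt
Reagents that add atoms: none
Why: Au(I)-catalysed 5-endo-dig hydroalkoxylation of the α′-hydroxy ynone gives the bridging 3(2H)-furanone; no stereocentre is touched.

**Step 18**
Reactants: 22; 23, tiglic acid
Product: 24, 15-O-TBDPS lychnophorolide B
Conditions: tiglic acid, 2,4,6-trichlorobenzoyl chloride, Et3N, toluene; then 22, DMAP, rt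
Reagents that add atoms: tiglic acid (23), C/C=C(\C)C(=O)O
Why: Yamaguchi esterification of the only free hydroxyl (secondary C8–OH); the E-configured tiglate is the thermodynamically stable isomer.

**Step 19**
Reactants: 24
Product: 25, lychnophorolide B
Conditions: HF·pyridine, pyridine/THF, 0 °C to rt
Reagents that add atoms: none
Why: Buffered fluoride cleavage of the primary TBDPS ether is mild enough for the enoate, furanone and α-methylene lactone Michael acceptors.

## Compound list

1 | (S)-5-(hydroxymethyl)dihydrofuran-2(3H)-one | O=C1CC[C@@H](CO)O1 | starting material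
2 | (S)-5-{[(triethylsilyl)oxy]methyl}dihydrofuran-2(3H)-one | O=C1CC[C@@H](CO[Si](CC)(CC)CC)O1 | intermediate
3 | iodomethane | CI | starting material
4 | (3RS,5S)-3-methyl-5-(TESOCH2) lactone | O=C1C(C)C[C@@H](CO[Si](CC)(CC)CC)O1 | intermediate
5 | (3R,5S)-3-hydroxy-3-methyl-5-(TESOCH2) lactone | O=C1[C@](C)(O)C[C@@H](CO[Si](CC)(CC)CC)O1 | intermediate
6 | (3R,5S)-3-methyl-5-(TESOCH2)oxolane-2,3-diol (lactol) | OC1[C@](C)(O)C[C@@H](CO[Si](CC)(CC)CC)O1 | intermediate
7 | ethynylmagnesium bromide | C#C[Mg]Br | starting material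
8 | (3RS,4R,6S)-4-methyl-7-(TESO)hept-1-yne-3,4,6-triol | C#CC(O)[C@](C)(O)C[C@H](O)CO[Si](CC)(CC)CC | intermediate
9 | (3RS,4R,6S)-4-methyl-3,4,6,7-tetrakis(TESO)hept-1-yne | C#CC(O[Si](CC)(CC)CC)[C@](C)(O[Si](CC)(CC)CC)C[C@H](O[Si](CC)(CC)CC)CO[Si](CC)(CC)CC | intermediate
10 | (2S,4R,5RS)-4-methyl-2,4,5-tris(TESO)hept-6-ynal | C#CC(O[Si](CC)(CC)CC)[C@](C)(O[Si](CC)(CC)CC)C[C@H](O[Si](CC)(CC)CC)C=O | intermediate
11 | methyl acrylate | C=CC(=O)OC | starting material
12 | Baylis–Hillman adduct, methyl (4S,6R)-3-hydroxy-6-methyl-2-methylidene-4,6,7-tris(TESO)non-8-ynoate | C#CC(O[Si](CC)(CC)CC)[C@](C)(O[Si](CC)(CC)CC)C[C@H](O[Si](CC)(CC)CC)C(O)C(=C)C(=O)OC | intermediate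
13 | but-2-yne-1,4-diol | OCC#CCO | starting material
14 | 4-(TBDPSO)but-2-yn-1-ol | OCC#CCO[Si](c1ccccc1)(c1ccccc1)C(C)(C)C | intermediate
15 | (Z)-4-(TBDPSO)-3-iodobut-2-en-1-ol | OC/C=C(\I)CO[Si](c1ccccc1)(c1ccccc1)C(C)(C)C | intermediate
16 | (Z)-4-(TBDPSO)-3-iodobut-2-enal | O=C/C=C(\I)CO[Si](c1ccccc1)(c1ccccc1)C(C)(C)C | intermediate
17 | Sonogashira enynal (Baylis–Hillman alcohol) | O=C/C=C(/CO[Si](c1ccccc1)(c1ccccc1)C(C)(C)C)C#CC(O[Si](CC)(CC)CC)[C@](C)(O[Si](CC)(CC)CC)C[C@H](O[Si](CC)(CC)CC)C(O)C(=C)C(=O)OC | intermediate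
18 | (Z)-allylic bromide enynal | O=C/C=C(/CO[Si](c1ccccc1)(c1ccccc1)C(C)(C)C)C#CC(O[Si](CC)(CC)CC)[C@](C)(O[Si](CC)(CC)CC)C[C@H](O[Si](CC)(CC)CC)/C=C(\CBr)C(=O)OC | intermediate
19 | tris-TES macrocyclic enyne trans-lactone | C=C1C(=O)O[C@@H]2/C=C(/CO[Si](c3ccccc3)(c3ccccc3)C(C)(C)C)C#CC(O[Si](CC)(CC)CC)[C@](C)(O[Si](CC)(CC)CC)C[C@H](O[Si](CC)(CC)CC)[C@@H]12 | intermediate
20 | macrocyclic triol | C=C1C(=O)O[C@@H]2/C=C(/CO[Si](c3ccccc3)(c3ccccc3)C(C)(C)C)C#CC(O)[C@](C)(O)C[C@H](O)[C@@H]12 | intermediate
21 | macrocyclic α′-hydroxy ynone | C=C1C(=O)O[C@@H]2/C=C(/CO[Si](c3ccccc3)(c3ccccc3)C(C)(C)C)C#CC(=O)[C@](C)(O)C[C@H](O)[C@@H]12 | intermediate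
22 | 8-hydroxy furanone core (15-O-TBDPS) | C=C1C(=O)O[C@@H]2/C=C(/CO[Si](c4ccccc4)(c4ccccc4)C(C)(C)C)C3=CC(=O)[C@@](C)(C[C@H](O)[C@@H]12)O3 | intermediate
23 | tiglic acid | C/C=C(\C)C(=O)O | starting material
24 | 15-O-TBDPS lychnophorolide B | C=C1C(=O)O[C@@H]2/C=C(/CO[Si](c4ccccc4)(c4ccccc4)C(C)(C)C)C3=CC(=O)[C@@](C)(C[C@H](OC(=O)/C(C)=C/C)[C@@H]12)O3 | intermediate
25 | lychnophorolide B, (6R,7R,8S,10R) | C=C1C(=O)O[C@@H]2/C=C(/CO)C3=CC(=O)[C@@](C)(C[C@H](OC(=O)/C(C)=C/C)[C@@H]12)O3 | target

## Step count and risks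

Total steps: 19. Longest linear sequence: 16 (steps 1–8, then 12–19); the iodoenal branch is 3 steps (9–11).

Three steps most likely to fail:

1. **Step 14, Cr-mediated macrocyclisation/lactonisation.** Risks are ring strain, oligomerisation and incomplete control of the C6/C7 configuration.

2. **Step 17, Au-catalysed furanone formation inside the strained macrocycle.** Risks are sluggish cyclisation or competing transannular reactions. Fallback: invert the ring order. Carry the C1/C10 diol unprotected (or as an acetonide) so that oxidation and furanone formation are done on the acyclic Sonogashira product, then close the carbocycle by the Cr-Barbier onto the furanone dienal.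

3. **Step 8, Baylis–Hillman reaction on a hindered, epimerisable α-silyloxy aldehyde.** Risks are a slow reaction, C8 epimerisation and 1,2-silyl migration. Fallback: build the same adduct by an aldol/elimination sequence. Add the lithium enolate of methyl 3-(phenylselanyl)propanoate to 10 at −78 °C, then eliminate the selenoxide with H2O2 to give 12.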